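**Retrosynthetic overview**
- The bridge C7–CH(CH3)–C7′ is cut last: the quinone-methide half adds through its C7 to an ortho-quinone methide made from the 7-(1-hydroxyethyl) lactone half, under a chiral phosphoric acid that sets the bridge centre.
- Both halves come from one monomer, (3R,4S)-6,8-dihydroxy-3,4,5-trimethylisochroman-1-one: C7 acetylation and reduction give the lower half; lactone → lactol → dehydration gives the upper pyrano-quinone methide.
- The trans C4 methyl of the monomer comes from benzylic methylation of the (3R)-3-methyl lactone. That lactone is made by the key C3–O ring closure, an enantioselective Markovnikov hydrolactonization of a 2-allylbenzoic acid.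
- The 2-allylbenzoic acid comes from carboxylate-directed C–H allylation of 2,4-dimethoxy-5-methylbenzoic acid, itself made from 5-bromo-2,4-dimethoxybenzoic acid.
- Ring order: the benzene ring is bought; the lactone ring is closed once by C–O bond formation (step 3); the same ring becomes the pyran of the upper half (step 8); the halves are joined last (step 9).

Assumptions: the name is read as dicitrinone H and the structure is taken from the SMILES (upper half drawn as the 6-hydroxy-8-oxo tautomer; the tautomers equilibrate); the catalyst antipodes written in steps 3 and 9 are working assignments, and the mirror-image catalyst is used if the first run shows the opposite sense.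

**Step 1**
Reactants: 1 5-bromo-2,4-dimethoxybenzoic acid
Product: 2 2,4-dimethoxy-5-methylbenzoic acid
Conditions: trimethylboroxine (0.5 equiv), Pd(dppf)Cl2 (3 mol %), K2CO3 (3 equiv), dioxane–H2O, 100 °C
Reagents that add atoms: trimethylboroxine, CB1OB(C)OB(C)O1
Why: Suzuki–Miyaura methylation of an aryl bromide, with the carboxylate inert under the basic conditions and no stereocentre involved.

**Step 2**
Reactants: 2 2,4-dimethoxy-5-methylbenzoic acid
Product: 3 2-allyl-4,6-dimethoxy-3-methylbenzoic acid
Conditions: allyl acetate (2 equiv), [RuCl2(p-cymene)]2 (4 mol %), K3PO4 (30 mol %), 2,2,2-trichloroethanol, 50 °C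
Reagents that add atoms: allyl acetate, C=CCOC(C)=O
Why: Carboxylate-directed ruthenium-catalysed ortho-C–H allylation (alkene insertion, then β-acetoxy elimination); the acid has only one free ortho C–H, so the position is fixed.

**Step 3**
Reactants: 3 2-allyl-4,6-dimethoxy-3-methylbenzoic acid
Product: 4 (3R)-6,8-dimethoxy-3,5-dimethylisochroman-1-one
Conditions: (S,S)-[N,N′-bis(3,5-di-tert-butylsalicylidene)-1,2-cyclohexanediaminato]cobalt (C36H52CoN2O2, divalent cobalt, 5 mol %), N-fluoro-2,4,6-trimethylpyridinium tetrafluoroborate (1.3 equiv), PhSiH3 (1.2 equiv), PhCF3, 0 °C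
Reagents that add atoms: none
Why: Proposed new method: an enantioselective hydrogen-atom-transfer/radical–polar-crossover hydrolactonization (Markovnikov, 6-exo) that closes a benzo-fused δ-lactone from a 2-allylbenzoic acid, in which the trivalent cobalt hydride formed from the salen complex, the N–F oxidant and the silane gives H• to the terminal CH2, the secondary C3 radical is captured by cobalt, the alkylcobalt is oxidized to the tetravalent state and the ortho-carboxylate displaces cobalt intramolecularly to form the C3–O bond, the two diastereomeric alkylcobalt species interconverting by homolysis faster than displacement so that the chiral salen ligand selects the (R) centre, while a radical rather than cationic C3 avoids the 1,2-hydride shift that would lead to the phthalide; closest known reaction type: cobalt–salen hydrogen-atom-transfer hydroalkoxylation and hydrolactonization of unactivated alkenes, whose enantioselective form is established for five-membered cyclic ethers but not for a six-membered benzo-lactone from a hindered, electron-rich 2-allylbenzoic acid.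

**Step 4**
Reactants: 4 (3R)-6,8-dimethoxy-3,5-dimethylisochroman-1-one
Product: 5 (3R,4S)-6,8-dimethoxy-3,4,5-trimethylisochroman-1-one
Conditions: LiN(i-Pr)2 (1.1 equiv), THF, −78 °C; MeI (1.5 equiv), −78 → −40 °C
Reagents that add atoms: iodomethane, CI
Why: Lateral (ortho-toluate-type) lithiation at C4 gives a planar benzylic anion conjugated with the lactone carbonyl, and MeI adds axially on the face anti to the pseudo-axial C3 methyl (1,2-induction as in alkylation of six-membered lactone enolates) to give the trans (4S) product, the ring C3–O bond lying near the nodal plane of the carbanion so that E1cB ring opening is slow at −78 °C.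

**Step 5**
Reactants: 5 (3R,4S)-6,8-dimethoxy-3,4,5-trimethylisochroman-1-one
Product: 6 (3R,4S)-6,8-dihydroxy-3,4,5-trimethylisochroman-1-one
Conditions: BBr3 (4 equiv), CH2Cl2, −78 → 0 °C; then H2O
Reagents that add atoms: none
Why: Lewis-acid cleavage of both aryl methyl ethers with BBr3, which leaves the lactone and the two stereocentres untouched at or below 0 °C.

**Step 6**
Reactants: 6 (3R,4S)-6,8-dihydroxy-3,4,5-trimethylisochroman-1-one
Product: 7 (3R,4S)-7-acetyl-6,8-dihydroxy-3,4,5-trimethylisochroman-1-one
Conditions: Ac2O (1.5 equiv), BF3·OEt2 (solvent), 70 °C; then aq. MeOH, reflux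
Reagents that add atoms: acetic anhydride, CC(=O)OC(C)=O
Why: Friedel–Crafts C-acetylation (BF3-mediated, through the O-acetate and a Fries-type shift) at C7, the only unsubstituted ring carbon, which is activated by two ortho hydroxyls and is meta to the lactone carbonyl.

**Step 7**
Reactants: 7 (3R,4S)-7-acetyl-6,8-dihydroxy-3,4,5-trimethylisochroman-1-one
Product: 8 (3R,4S)-6,8-dihydroxy-7-(1-hydroxyethyl)-3,4,5-trimethylisochroman-1-one (both carbinol epimers)
Conditions: NaBH4 (2 equiv), THF–MeOH, 0 °C; pH 7 buffer; used crude
Reagents that add atoms: none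
Why: Borohydride reduction of the aryl ketone without touching the lactone; the new carbinol centre need not be controlled because it is erased when the ortho-quinone methide forms in step 9.

**Step 8**
Reactants: 6 (3R,4S)-6,8-dihydroxy-3,4,5-trimethylisochroman-1-one
Product: 10 (3R,4S)-6-hydroxy-3,4,5-trimethyl-3,4-dihydro-8H-isochromen-8-one (decarboxycitrinin drawn as its 6-hydroxy-8-oxo tautomer), via lactol 9 (not isolated)
Conditions: i-Bu2AlH (3.5 equiv), THF–CH2Cl2, −78 → −40 °C; then 1 M HCl, rt
Reagents that add atoms: none
Why: Partial lactone reduction, in which excess i-Bu2AlH first caps both phenols as aluminium phenoxides and then adds one hydride to give the stable cyclic lactol aluminate, and on acidic work-up lactol 9 loses water spontaneously to the vinylogous-acid quinone methide (the citrinin hydrate to citrinin equilibrium), with C3 and C4 untouched.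

**Step 9**
Reactants: 8 (3R,4S)-6,8-dihydroxy-7-(1-hydroxyethyl)-3,4,5-trimethylisochroman-1-one; 10 (3R,4S)-6-hydroxy-3,4,5-trimethyl-3,4-dihydro-8H-isochromen-8-one
Product: 12 dicitrinone H, via ortho-quinone methide 11 (not isolated)
Conditions: (R)-TRIP [(R)-3,3′-bis(2,4,6-triisopropylphenyl)-1,1′-binaphthyl-2,2′-diyl hydrogen phosphate] (10 mol %), 4 Å MS, PhCF3–CH2Cl2, −30 → 0 °C
Reagents that add atoms: none
Why: The chiral phosphoric acid ionizes the carbinol to ortho-quinone methide 11 and, as its phosphate, hydrogen-bonds both 11 and the enol OH of 10, so that the nucleophilic C7 of 10 adds to one face of the ethylidene carbon (enantioselective conjugate addition to an in situ ortho-quinone methide, a Michael/Friedel–Crafts-type alkylation) and sets the (R) bridge centre under catalyst control, homo-coupling being impossible because 8 has no free ring position.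

**Compound list**
1 | 5-bromo-2,4-dimethoxybenzoic acid | COc1cc(OC)c(C(=O)O)cc1Br | starting material
2 | 2,4-dimethoxy-5-methylbenzoic acid | COc1cc(OC)c(C(=O)O)cc1C | intermediate
3 | 2-allyl-4,6-dimethoxy-3-methylbenzoic acid | COc1cc(OC)c(C(=O)O)c(CC=C)c1C | intermediate
4 | (3R)-6,8-dimethoxy-3,5-dimethylisochroman-1-one | Cc1c(OC)cc(OC)c2c1C[C@@H](C)OC2=O | intermediate
5 | (3R,4S)-6,8-dimethoxy-3,4,5-trimethylisochroman-1-one | Cc1c(OC)cc(OC)c2c1[C@H](C)[C@@H](C)OC2=O | intermediate
6 | (3R,4S)-6,8-dihydroxy-3,4,5-trimethylisochroman-1-one | Cc1c(O)cc(O)c2c1[C@H](C)[C@@H](C)OC2=O | intermediate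
7 | (3R,4S)-7-acetyl-6,8-dihydroxy-3,4,5-trimethylisochroman-1-one | Cc1c(O)c(C(C)=O)c(O)c2c1[C@H](C)[C@@H](C)OC2=O | intermediate
8 | (3R,4S)-6,8-dihydroxy-7-(1-hydroxyethyl)-3,4,5-trimethylisochroman-1-one (carbinol epimers) | Cc1c(O)c(C(C)O)c(O)c2c1[C@H](C)[C@@H](C)OC2=O | intermediate
9 | (3R,4S)-3,4,5-trimethylisochromane-1,6,8-triol (lactol, C1 epimers, not isolated) | Cc1c(O)cc(O)c2c1[C@H](C)[C@@H](C)OC2O | intermediate
10 | (3R,4S)-6-hydroxy-3,4,5-trimethyl-3,4-dihydro-8H-isochromen-8-one (decarboxycitrinin, 6-hydroxy-8-oxo tautomer) | CC1=C2C(=CO[C@H](C)[C@H]2C)C(=O)C=C1O | intermediate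
11 | (3R,4S)-7-ethylidene-6-hydroxy-3,4,5-trimethyl-3,4-dihydro-1H-isochromene-1,8(7H)-dione (ortho-quinone methide, not isolated) | CC=C1C(O)=C(C)C2=C(C1=O)C(=O)O[C@H](C)[C@H]2C | intermediate
12 | dicitrinone H | CC1=C2C(=CO[C@H](C)[C@H]2C)C(=O)C([C@H](C)c2c(O)c(C)c3c(c2O)C(=O)O[C@H](C)[C@H]3C)=C1O | target

**Step count**
Total: 9 steps. Longest linear sequence: 8 steps (1 → 2 → 3 → 4 → 5 → 6 → 7 → 9); step 8 is a one-step branch from 6.

**Three steps most likely to fail**

Step 3 (the proposed hydrolactonization). Reversible hydrogen-atom transfer may move the allyl double bond into conjugation, which then leads to the five-membered phthalide. The N–F oxidant may attack the electron-rich ring, and the ee for a six-membered closure may be modest. Fallback, known chemistry: setting out from 2, a carboxylate-directed palladium-catalysed ortho-C–H alkylation with (R)-propylene oxide (Pd(OAc)2 5 mol %, N-acetyl-L-tert-leucine, KOAc, (CF3)2CHOH, 75 °C). The aryl–palladium bond opens the epoxide at CH2 and the alkoxide lactonizes, so the C3–O stereocentre is taken unchanged from the epoxide. This comes back to the route at 4, bypasses steps 2 and 3, and makes no compound outside the list (F0).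

Step 4 (C4 methylation). The benzylic anion may open the ring by β-elimination of the carboxylate, or the trans:cis ratio may be low. Fallback: setting out from 2, the same type of palladium-catalysed C–H alkylation is run with (2S,3S)-2,3-epoxybutane. Stereospecific SN2 opening with inversion at the carbon that becomes C4 gives the cis lactone (3S,4S)-6,8-dimethoxy-3,4,5-trimethylisochroman-1-one F1. LiOH opens it to 2-[(2S,3S)-3-hydroxybutan-2-yl]-4,6-dimethoxy-3-methylbenzoic acid F2. Mitsunobu lactonization (PPh3, DIAD, THF, 0 °C, high dilution) re-closes the ring with inversion at C3 and comes back to the route at 5. Both centres are then fixed by stereospecific steps, not by facial selectivity. Internal epoxides are not established substrates for this alkylation, which is the weak link of this fallback.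

Step 9 (bridge-forming coupling). Catalyst control over the bridge centre may be poor with two chiral partners, the sense of induction is not known in advance, and the addition may be reversible under acid. Fallback: setting out from 6, acid-catalysed condensation with acetaldehyde (0.5 equiv, cat. HCl, AcOH, rt) gives the symmetric 1,1-bis[(3R,4S)-6,8-dihydroxy-3,4,5-trimethyl-1-oxoisochroman-7-yl]ethane F3, whose bridge carbon is not a stereocentre. Mono-reduction with i-Bu2AlH as in step 8 passes through the mono-lactol 1-[(3R,4S)-1,6,8-trihydroxy-3,4,5-trimethylisochroman-7-yl]-1-[(3R,4S)-6,8-dihydroxy-3,4,5-trimethyl-1-oxoisochroman-7-yl]ethane F4. Acidic work-up gives 12 and its bridge epimer (S)-bridge dicitrinone H F5 in about equal amounts, separated by preparative HPLC; this comes back to the route at 12.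

**Further compounds**
F0 | step 3 | none | none
F1 | step 4 | (3S,4S)-6,8-dimethoxy-3,4,5-trimethylisochroman-1-one | Cc1c(OC)cc(OC)c2c1[C@H](C)[C@H](C)OC2=O
F2 | step 4 | 2-[(2S,3S)-3-hydroxybutan-2-yl]-4,6-dimethoxy-3-methylbenzoic acid | Cc1c(OC)cc(OC)c(C(=O)O)c1[C@H](C)[C@H](C)O
F3 | step 9 | 1,1-bis[(3R,4S)-6,8-dihydroxy-3,4,5-trimethyl-1-oxoisochroman-7-yl]ethane | CC(c1c(O)c(C)c2c(c1O)C(=O)O[C@H](C)[C@H]2C)c1c(O)c(C)c2c(c1O)C(=O)O[C@H](C)[C@H]2C
F4 | step 9 | 1-[(3R,4S)-1,6,8-trihydroxy-3,4,5-trimethylisochroman-7-yl]-1-[(3R,4S)-6,8-dihydroxy-3,4,5-trimethyl-1-oxoisochroman-7-yl]ethane | CC(c1c(O)c(C)c2c(c1O)C(O)O[C@H](C)[C@H]2C)c1c(O)c(C)c2c(c1O)C(=O)O[C@H](C)[C@H]2C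
F5 | step 9 | (S)-bridge dicitrinone H | CC1=C2C(=CO[C@H](C)[C@H]2C)C(=O)C([C@@H](C)c2c(O)c(C)c3c(c2O)C(=O)O[C@H](C)[C@H]3C)=C1O
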